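One mole of starting material charged is an entry that must close: it ends as target, or it stands among what the readings do not show.

| flask | starting material | catalyst | time |
|---|---|---|---|
| teal | 0.400 M | 0.0120 M |  |
| red | 0.160 M | 0.0120 M |  |
| blue | 0.400 M | 0.0180 M |  |
| ochre | 0.200 M | 0.0120 M |  |
| grey | 0.400 M | 0.0120 M | 42 h |

| run | time / h | [target] / M |
|---|---|---|
| teal run | 2.3 | 0.0564 |
| teal run | 4.7 | 0.1119 |
| teal run | 7.0 | 0.1540 |
| teal run | 9.3 | 0.1848 |
| teal run | 12 | 0.2045 |
| teal run | 14 | 0.2072 |
| red run | 2.3 | 0.0432 |
| red run | 4.7 | 0.0768 |
| red run | 7.0 | 0.0952 |
| red run | 9.3 | 0.1017 |
| red run | 12 | 0.1030 |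
| red run | 14 | 0.1034 |
| blue run | 2.3 | 0.0956 |
| blue run | 4.7 | 0.1905 |
| blue run | 7.0 | 0.2492 |
| blue run | 9.3 | 0.2611 |
| blue run | 12 | 0.2642 |
| blue run | 14 | 0.2670 |
| ochre run | 2.3 | 0.0475 |
| ochre run | 4.7 | 0.0863 |
| ochre run | 7.0 | 0.1110 |
| ochre run | 9.3 | 0.1226 |
| ochre run | 12 | 0.1195 |
| ochre run | 14 | 0.1230 |

(readings scatter by 0.002 M)

* the exponent of [starting material] in the starting rate at the charge of the teal run (at the point where two percent of the starting material have become target) (one fixed amount of target, the same in the runs compared)
* the exponent of [catalyst] in the starting rate at the charge of the teal run (at the point where two percent of the starting material have become target)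
* target in the grey run at 42 h, as a share of the starting material charged

- Overall: starting material -> target, with catalyst as catalyst.
- Constant volume, constant temperature.
- A reading of a species includes what of it is bound.
- An order is taken over about fifteen percent of the charge, up and down.

The teal flask opens with 0.400 M of starting material. Its last two readings differ by 0.002700 M, against a scatter of 0.002 M on each, so its books can be closed at the last one. There, 0.2072 M stands as target, a closing share of 51.8%, and 0.193 M is missing. The ratio of these two entries, the split 1.07, is the moles of target booked per mole missing, a selectivity factor read from the readings.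

The blue flask has the same charge and more catalyst, and it books 0.2670 M as target, more than teal. A catalyst does not shift an equilibrium, so the teal share is not an equilibrium share. At the catalyst level of teal, the closing share rises as the charge falls: 61.5% in ochre and 64.6% in red, both above teal. The reckoning made here reads the missing entry as a second exit competing with target formation. The grey flask repeats the teal recipe, so its split should repeat too, which gives 51.7% at the asked time.

The forecast gave 0.2 and 1.33 for the two exponents and 55% for grey, holding of teal that “its catalyst seems to die”. Its share lies close to the one reckoned here, but the grounds differ: a failing catalyst there, a second exit here.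

The flask gives 0.35 and 0.95 for the exponents and 52.3% for grey.

    catalyst + starting material ⇌ catalyst-substrate complex, settled at all times (6.510 L mol⁻¹)
    catalyst-substrate complex + catalyst → target + 2 catalyst (421.2 L mol⁻¹ h⁻¹)
    starting material → target (0.03780 h⁻¹)
    starting material → decomposed substrate (0.1177 h⁻¹)

Grey closes with a split of 1.10, leaving 47.7% of its charge missing. Conversion into decomposed substrate accounts for 100% of that shortfall, and with this exit taken away the same run ends at >99.9%. Carried to the blue flask, with the same charge and 1.50 times the catalyst, the split reads 2.01, which is 1.88 times that of teal, and the missing entry there is 0.133 M.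

The data were generated by integration with made-up constants, noise included.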